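**Retrosynthetic overview**
1. Target ⇐ acylation of the 6α-hydroxyl of the 8α,9α-epoxy diol; the epoxide comes from the C8=C9 alkene by 6α-OH-directed oxygen transfer; the C4 carbinol comes from a C4 ketone and an isopropyl nucleophile entering on the α face.
2. The seven-membered ring (C1, C5–C10) is closed last, on a purchased ring A, by an intramolecular enone–olefin [2+2] photocycloaddition: C1–C10 closes the ring and makes the quaternary C1; the partner bond C5–C9 is not in the target.
3. Enabling feature: the C4=O/C5=C1 enone of ring A, with the C9=C10 vinyl group held three atoms (C6–C8) from C5 (1,5-closure), and the C6 silyloxy stereocentre, whose allylic 1,3-strain with the C1 methyl fixes the face. C5–C9 is α to the C4 ketone and next to the C8 leaving group, so SmI2 cuts it and leaves C8=C9.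
4. Photosubstrate ⇐ 2-lithio enone ketal + Weinreb amide (C5–C6), with C6 set by Corey–Bakshi–Shibata reduction; the amide ⇐ acetamide enolate + methyl vinyl ketone (C7–C8).
5. Ring order: ring A (commercial cyclopentenone) → seven-membered ring together with a temporary cyclobutane and cyclopentane (step 8) → temporary rings opened (step 9) → oxirane (step 12).

Key step: step 8

Remark: names use daucane numbering (C1 quaternary methyl carbon, C4 carbinol, C5 ring-fusion CH, C6 oxygenated, C8=C9, C10); β is the face of the C1 methyl; C8 of compounds 4, 5 and 9–13 is carried as both epimers because it becomes sp2 in step 9.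

**Step 1**
Reactants: 1 N-methoxy-N-methylacetamide; 2 but-3-en-2-one
Product: 4 3-hydroxy-N-methoxy-N,3-dimethylpent-4-enamide (racemic), via lithium amide enolate 3 (not isolated)
Conditions: LiN(iPr)2, THF, −78 °C; then 2; aq. NH4Cl
Reagents that add atoms: none
Why: Kinetic aldol-type 1,2-addition of the lithium amide enolate to the enone carbonyl at low temperature should give the tertiary allylic alcohol, racemic without consequence.

**Step 2**
Reactants: 4 3-hydroxy-N-methoxy-N,3-dimethylpent-4-enamide
Product: 5 N-methoxy-3-(methoxymethoxy)-N,3-dimethylpent-4-enamide (racemic)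
Conditions: MeOCH2Cl, iPr2NEt, Bu4NI (cat.), CH2Cl2, 40 °C
Reagents that add atoms: chloromethyl methyl ether, COCCl
Why: O-alkylation of the hindered tertiary alcohol by the reactive α-chloro ether gives an acetal that survives organolithium, borane, silylation and mild acid and later serves as an alkoxide leaving group.

**Step 3**
Reactants: 6 2-bromo-3-methylcyclopent-2-en-1-one
Product: 7 6-bromo-7-methyl-1,4-dioxaspiro[4.4]non-6-ene
Conditions: HOCH2CH2OH, p-TsOH (cat.), benzene, reflux, Dean–Stark
Reagents that add atoms: ethane-1,2-diol, OCCO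
Why: Acid-catalysed ketalisation with azeotropic removal of water, the α-bromo substituent holding the double bond in place.

**Step 4**
Reactants: 7 6-bromo-7-methyl-1,4-dioxaspiro[4.4]non-6-ene; 5 N-methoxy-3-(methoxymethoxy)-N,3-dimethylpent-4-enamide
Product: 9 3-(methoxymethoxy)-3-methyl-1-(7-methyl-1,4-dioxaspiro[4.4]non-6-en-6-yl)pent-4-en-1-one (racemic), via vinyllithium 8 (not isolated)
Conditions: n-BuLi, THF, −78 °C; then 5, −78 → −20 °C; aq. NH4Cl
Reagents that add atoms: none
Why: Bromine–lithium exchange gives the α-keto vinyl anion equivalent, and Weinreb acylation stops at the ketone through the chelated tetrahedral intermediate.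

**Step 5**
Reactants: 9 3-(methoxymethoxy)-3-methyl-1-(7-methyl-1,4-dioxaspiro[4.4]non-6-en-6-yl)pent-4-en-1-one
Product: 10 (1S)-3-(methoxymethoxy)-3-methyl-1-(7-methyl-1,4-dioxaspiro[4.4]non-6-en-6-yl)pent-4-en-1-ol (both C3 epimers of the chain)
Conditions: (R)-1-methyl-3,3-diphenyltetrahydro-1H,3H-pyrrolo[1,2-c][1,3,2]oxazaborole (0.2 equiv), catecholborane, toluene, −78 °C
Reagents that add atoms: none
Why: Corey–Bakshi–Shibata reduction, in which the oxazaborolidine distinguishes the tetrasubstituted alkenyl group (large) from the methylene group (small), should give the (S)-carbinol (C6), and catecholborane leaves the vinyl group untouched.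

**Step 6**
Reactants: 10 (1S)-3-(methoxymethoxy)-3-methyl-1-(7-methyl-1,4-dioxaspiro[4.4]non-6-en-6-yl)pent-4-en-1-ol
Product: 11 tert-butyldimethylsilyl ether of 10
Conditions: TBSOTf, 2,6-lutidine, CH2Cl2, −78 → 0 °C
Reagents that add atoms: tert-butyldimethylsilyl trifluoromethanesulfonate, CC(C)(C)[Si](C)(C)OS(=O)(=O)C(F)(F)F
Why: Silylation of the hindered allylic alcohol by the silyl triflate installs the bulky, non-chelating group that the facial control in steps 8 and 9 relies on.

**Step 7**
Reactants: 11 tert-butyldimethylsilyl ether of 10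
Product: 12 2-[(1S)-1-(tert-butyldimethylsilyloxy)-3-(methoxymethoxy)-3-methylpent-4-en-1-yl]-3-methylcyclopent-2-en-1-one
Conditions: pyridinium p-toluenesulfonate (cat.), acetone/H2O, rt
Reagents that add atoms: water, O
Why: Mild acid hydrolysis of the allylic ketal frees the enone chromophore, while the silyl and methoxymethyl ethers should survive.

**Step 8**
Reactants: 12 2-[(1S)-1-(tert-butyldimethylsilyloxy)-3-(methoxymethoxy)-3-methylpent-4-en-1-yl]-3-methylcyclopent-2-en-1-one
Product: 13 photoadduct, 2-(tert-butyldimethylsilyloxy)-4-(methoxymethoxy)-4,7-dimethyltricyclo[5.3.0.0(1,5)]decan-10-one (daucane numbering: C4 ketone, new bonds C1–C10 and C5–C9 on the α face, C1 methyl β, 6S silyloxy group on the β side)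
Conditions: hν (350 nm, Pyrex), CH2Cl2 (0.005 M, degassed), 0 °C
Reagents that add atoms: none
Why: n→π* excitation and intersystem crossing give the triplet enone, which adds to the vinyl group as in the known intramolecular enone–olefin [2+2] photocycloadditions of 2-(pent-4-enyl)cycloalk-2-enones. The first bond C5–C9 closes the temporary five-membered ring by 5-exo attack (rule of five), and coupling of the resulting 1,4-biradical (tertiary C1, primary C10) forms C1–C10, which closes the cyclobutane and with it the seven-membered ring C1–C10–C9–C8–C7–C6–C5 of the target. C1 and C5 are set by the C6 stereocentre: allylic 1,3-strain with the C1 methyl holds H6 in the enone plane, the silyloxy group on the β face and the tether on the α face, so both bonds form on the α face and the methyl ends up β (1R). C9 is fixed by the cis fusion that the three-atom tether enforces, and C8 stays a mixture that step 9 erases. The step needs straight rather than crossed regiochemistry, secured by the three-atom tether on the enone α-carbon, and α rather than β facial attack, secured by the bulky silyl ether at C6.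

**Step 9**
Reactants: 13 photoadduct
Product: 15 (3aS,4S,8aR)-4-(tert-butyldimethylsilyloxy)-6,8a-dimethyl-2,3a,4,5,8,8a-hexahydroazulen-3(1H)-one (trans-fused; daucane 1R,5S,6S), via samarium enolate 14 (not isolated)
Conditions: SmI2, HMPA, THF, −78 °C; then 2,6-di-tert-butyl-4-methylphenol, −78 °C; aq. NH4Cl
Reagents that add atoms: none
Why: Proposed new method: electron transfer from SmI2 to the C4 ketone gives a ketyl whose exocyclic α-cyclobutane bond C5–C9 (best aligned with the ketyl π system) cleaves with release of strain to the samarium enolate 14 and a secondary C9 radical; a second electron gives the C9 organosamarium, which expels the methoxymethoxide from C8 to form C8=C9 from either C8 epimer; 14 should then be protonated on the α face, flanked only by the C6–O bond and C10 when H6 eclipses the enolate oxygen, whereas C7 and the C1 methyl flank the β face; the closest known reactions are the SmI2-induced ring opening of cyclobutyl ketones from [2+2] photoadducts and the Boord-type reductive elimination of β-alkoxy organometallics.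

**Step 10**
Reactants: 15 (3aS,4S,8aR)-4-(tert-butyldimethylsilyloxy)-6,8a-dimethyl-2,3a,4,5,8,8a-hexahydroazulen-3(1H)-one
Product: 16 (3R,3aS,4S,8aR)-4-(tert-butyldimethylsilyloxy)-6,8a-dimethyl-3-(propan-2-yl)-1,2,3,3a,4,5,8,8a-octahydroazulen-3-ol
Conditions: iPrMgCl, LaCl3·2LiCl, THF, 0 °C
Reagents that add atoms: isopropylmagnesium chloride, CC(C)[Mg]Cl
Why: Grignard 1,2-addition, with the oxophilic lanthanum salt suppressing enolisation and β-hydride reduction, should occur on the α face, away from the C6 substituent on C5 and the C1 methyl, and set C4 with the hydroxyl β.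

**Step 11**
Reactants: 16 (3R,3aS,4S,8aR)-4-(tert-butyldimethylsilyloxy)-6,8a-dimethyl-3-(propan-2-yl)-1,2,3,3a,4,5,8,8a-octahydroazulen-3-ol
Product: 17 (3R,3aS,4S,8aR)-6,8a-dimethyl-3-(propan-2-yl)-1,2,3,3a,4,5,8,8a-octahydroazulene-3,4-diol
Conditions: Bu4NF, THF, rt
Reagents that add atoms: none
Why: Fluoride-induced desilylation, driven by the strength of the Si–F bond.

**Step 12**
Reactants: 17 (3R,3aS,4S,8aR)-6,8a-dimethyl-3-(propan-2-yl)-1,2,3,3a,4,5,8,8a-octahydroazulene-3,4-diol
Product: 18 8α,9α-epoxy diol (daucane 1R,4R,5S,6S,8R,9S)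
Conditions: VO(acac)2 (cat.), t-BuOOH, CH2Cl2, 0 °C → rt
Reagents that add atoms: tert-butyl hydroperoxide, CC(C)(C)OO
Why: Hydroxyl-directed epoxidation of a homoallylic alcohol: the vanadium alkoxide of the 6α-hydroxyl delivers oxygen to the α face of C8=C9, which is also the face away from the C1 methyl, setting C8 and C9.

**Step 13**
Reactants: 18 8α,9α-epoxy diol; 19 4-acetoxybenzoyl chloride
Product: 20 8α,9α-epoxy diol 6-(4-acetoxybenzoate)
Conditions: Et3N, 4-(dimethylamino)pyridine (cat.), CH2Cl2, 0 °C → rt
Reagents that add atoms: none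
Why: Acylation under nucleophilic catalysis takes the secondary 6-hydroxyl, while the tertiary 4-hydroxyl is too hindered and the basic medium spares the epoxide.

**Step 14**
Reactants: 20 8α,9α-epoxy diol 6-(4-acetoxybenzoate)
Product: 21 8α,9α-epoxy-4β-hydroxydaucan-6α-yl 4-hydroxybenzoate
Conditions: K2CO3 (cat.), MeOH, 0 °C
Reagents that add atoms: none
Why: Base-catalysed transesterification: the aryl acetate is far more electrophilic than the hindered alkyl aroate, so methanolysis should free the phenol only.

**Compound list**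
1 | N-methoxy-N-methylacetamide | CC(=O)N(C)OC | starting material
2 | but-3-en-2-one (methyl vinyl ketone) | CC(=O)C=C | starting material
3 | lithium 1-[methoxy(methyl)amino]ethen-1-olate (enolate of 1) | C=C(O[Li])N(C)OC | intermediate
4 | 3-hydroxy-N-methoxy-N,3-dimethylpent-4-enamide (racemic) | CON(C)C(=O)CC(C)(O)C=C | intermediate
5 | N-methoxy-3-(methoxymethoxy)-N,3-dimethylpent-4-enamide (racemic) | CON(C)C(=O)CC(C)(OCOC)C=C | intermediate
6 | 2-bromo-3-methylcyclopent-2-en-1-one | CC1=C(Br)C(=O)CC1 | starting material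
7 | 6-bromo-7-methyl-1,4-dioxaspiro[4.4]non-6-ene | CC1=C(Br)C2(CC1)OCCO2 | intermediate
8 | (7-methyl-1,4-dioxaspiro[4.4]non-6-en-6-yl)lithium | CC1=C([Li])C2(CC1)OCCO2 | intermediate
9 | 3-(methoxymethoxy)-3-methyl-1-(7-methyl-1,4-dioxaspiro[4.4]non-6-en-6-yl)pent-4-en-1-one (racemic) | CC1=C(C(=O)CC(C)(OCOC)C=C)C2(CC1)OCCO2 | intermediate
10 | (1S)-3-(methoxymethoxy)-3-methyl-1-(7-methyl-1,4-dioxaspiro[4.4]non-6-en-6-yl)pent-4-en-1-ol (both C3 epimers) | CC1=C([C@@H](O)CC(C)(OCOC)C=C)C2(CC1)OCCO2 | intermediate
11 | tert-butyldimethylsilyl ether of 10 | CC1=C([C@@H](O[Si](C)(C)C(C)(C)C)CC(C)(OCOC)C=C)C2(CC1)OCCO2 | intermediate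
12 | 2-[(1S)-1-(tert-butyldimethylsilyloxy)-3-(methoxymethoxy)-3-methylpent-4-en-1-yl]-3-methylcyclopent-2-en-1-one | CC1=C([C@@H](O[Si](C)(C)C(C)(C)C)CC(C)(OCOC)C=C)C(=O)CC1 | intermediate
13 | photoadduct, 2-(tert-butyldimethylsilyloxy)-4-(methoxymethoxy)-4,7-dimethyltricyclo[5.3.0.0(1,5)]decan-10-one (cyclobutane on the α face, silyloxy group β, both C8 epimers) | O=C1CC[C@]2(C)C[C@H]3C(C)(OCOC)C[C@H](O[Si](C)(C)C(C)(C)C)[C@@]123 | intermediate
14 | diiodosamarium enolate of 15 (C4=C5 enolate, daucane 1R,6S) | CC1=CC[C@@]2(C)CCC(O[Sm](I)I)=C2[C@@H](O[Si](C)(C)C(C)(C)C)C1 | intermediate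
15 | (3aS,4S,8aR)-4-(tert-butyldimethylsilyloxy)-6,8a-dimethyl-2,3a,4,5,8,8a-hexahydroazulen-3(1H)-one | O=C1CC[C@]2(C)CC=C(C)C[C@H](O[Si](C)(C)C(C)(C)C)[C@H]21 | intermediate
16 | (3R,3aS,4S,8aR)-4-(tert-butyldimethylsilyloxy)-6,8a-dimethyl-3-(propan-2-yl)-1,2,3,3a,4,5,8,8a-octahydroazulen-3-ol | CC(C)[C@]1(O)CC[C@]2(C)CC=C(C)C[C@H](O[Si](C)(C)C(C)(C)C)[C@H]21 | intermediate
17 | (3R,3aS,4S,8aR)-6,8a-dimethyl-3-(propan-2-yl)-1,2,3,3a,4,5,8,8a-octahydroazulene-3,4-diol | CC(C)[C@]1(O)CC[C@]2(C)CC=C(C)C[C@H](O)[C@H]21 | intermediate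
18 | 8α,9α-epoxy diol | CC(C)[C@]1(O)CC[C@]2(C)C[C@@H]3O[C@]3(C)C[C@H](O)[C@H]21 | intermediate
19 | 4-acetoxybenzoyl chloride | CC(=O)Oc1ccc(cc1)C(Cl)=O | starting material
20 | 8α,9α-epoxy diol 6-(4-acetoxybenzoate) | CC(C)[C@]1(O)CC[C@]2(C)C[C@@H]3O[C@]3(C)C[C@H](OC(=O)c3ccc(OC(C)=O)cc3)[C@H]21 | intermediate
21 | 8α,9α-epoxy-4β-hydroxydaucan-6α-yl 4-hydroxybenzoate | CC(C)[C@]1(O)CC[C@]2(C)C[C@@H]3O[C@]3(C)C[C@H](OC(=O)c3ccc(O)cc3)[C@H]21 | target

**Totals**
Total steps: 14. Longest linear sequence: 13 (steps 1, 2, 4–14).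

**Steps most likely to fail**

Step 9 (Proposed new method). The secondary C9 radical formed on ring opening may take a hydrogen atom from the solvent before it is reduced, so that the cyclobutane opens without loss of the C8 oxygen and no alkene forms. The fallback uses known radical chemistry, sets out from 13 and returns at 15. ZnBr2 and n-PrSH in CH2Cl2 remove the methoxymethyl group to give the tertiary alcohol, the 8-hydroxy photoadduct F1. Acylation with N-phthalimidoyl chlorooxalate (Et3N, 4-(dimethylamino)pyridine) gives the tert-alkyl N-phthalimidoyl oxalate F2. Visible light with Ru(bpy)3(PF6)2 and Hantzsch ester releases the tertiary C8 radical, which opens the cyclobutane by β-scission of C9–C5 (cyclobutylcarbinyl opening to the α-keto radical) and is quenched by hydrogen-atom transfer to give 15.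

Step 10. Ketone 15 may enolise and epimerise at C5 toward the cis-fused ketone, which is probably the more stable one (or 14 may have been protonated on the β face in step 9); the Grignard reagent then attacks C4 from the wrong face, and β-hydride reduction can compete. The fallback no longer depends on C5 of 15, sets out from 13 and returns at 17. The conditions of step 9 are used, but enolate 14 is trapped with PhNTf2 to give the dienyl triflate F3. Coupling with iPrMgCl under Fe(acac)3 catalysis gives (1R,6S)-6-(tert-butyldimethylsilyloxy)dauca-4,8-diene F4. Bu4NF gives (1R,6S)-dauca-4,8-dien-6-ol F5, and Dess–Martin periodinane gives (1R)-dauca-4,8-dien-6-one F6, whose only stereocentre is C1. Luche reduction (NaBH4, CeCl3·7H2O) from the face opposite the C1 methyl gives (1R,6R)-dauca-4,8-dien-6-ol F7. VO(acac)2 and t-BuOOH epoxidise the allylic C4=C5 bond syn to the 6β-hydroxyl to give 4β,5β-epoxydauc-8-en-6β-ol F8. Dess–Martin oxidation gives 4β,5β-epoxydauc-8-en-6-one F9. SmI2 opens the epoxy ketone at C5 to give 4β-hydroxydauc-8-en-6-one F10, in which C5 settles under thermodynamic control with C6 trans to the isopropyl group and hydrogen-bonded to the 4β-hydroxyl. Evans–Saksena reduction with Me4NBH(OAc)3, directed by the 4β-hydroxyl, gives the anti-1,3-diol 17.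

Step 8. The biradical may close in the crossed sense, or rotamers about C5–C6 may erode the facial selectivity. The fallback sets out from 11 and returns at 13. Irradiation at 254 nm with (CuOTf)2·C6H6 in Et2O, where the metal holds both alkenes of the 1,6-diene and enforces straight closure from the ground-state complex, gives the ketal photoadduct F11. Pyridinium p-toluenesulfonate in wet acetone then gives 13.

**Further compounds**
F1 | step 9 | 8-hydroxy photoadduct (13 without the methoxymethyl group) | O=C1CC[C@]2(C)C[C@H]3C(C)(O)C[C@H](O[Si](C)(C)C(C)(C)C)[C@@]123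
F2 | step 9 | tert-alkyl N-phthalimidoyl oxalate of F1 | O=C1CC[C@]2(C)C[C@H]3C(C)(OC(=O)C(=O)ON4C(=O)c5ccccc5C4=O)C[C@H](O[Si](C)(C)C(C)(C)C)[C@@]123
F3 | step 10 | (1R,6S)-6-(tert-butyldimethylsilyloxy)-1,8-dimethylbicyclo[5.3.0]deca-4,8-dien-4-yl trifluoromethanesulfonate (daucane numbering) | CC1=CC[C@@]2(C)CCC(OS(=O)(=O)C(F)(F)F)=C2[C@@H](O[Si](C)(C)C(C)(C)C)C1
F4 | step 10 | (1R,6S)-6-(tert-butyldimethylsilyloxy)dauca-4,8-diene | CC1=CC[C@@]2(C)CCC(C(C)C)=C2[C@@H](O[Si](C)(C)C(C)(C)C)C1
F5 | step 10 | (1R,6S)-dauca-4,8-dien-6-ol | CC1=CC[C@@]2(C)CCC(C(C)C)=C2[C@@H](O)C1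
F6 | step 10 | (1R)-dauca-4,8-dien-6-one | CC1=CC[C@@]2(C)CCC(C(C)C)=C2C(=O)C1
F7 | step 10 | (1R,6R)-dauca-4,8-dien-6-ol | CC1=CC[C@@]2(C)CCC(C(C)C)=C2[C@H](O)C1
F8 | step 10 | 4β,5β-epoxydauc-8-en-6β-ol | CC1=CC[C@@]2(C)CC[C@]3(C(C)C)O[C@]23[C@H](O)C1
F9 | step 10 | 4β,5β-epoxydauc-8-en-6-one | CC1=CC[C@@]2(C)CC[C@]3(C(C)C)O[C@]23C(=O)C1
F10 | step 10 | 4β-hydroxydauc-8-en-6-one (trans-fused, 5α-H) | CC(C)[C@]1(O)CC[C@]2(C)CC=C(C)CC(=O)[C@H]21
F11 | step 8 | ethylene ketal of photoadduct 13 | C1COC2(O1)CC[C@]3(C)C[C@H]4C(C)(OCOC)C[C@H](O[Si](C)(C)C(C)(C)C)[C@@]234
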